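**Plan**

- Retrosynthetic cuts: the oxolane is opened at O1–C2 and at C4–C5, so that O1 and C5 leave together as formaldehyde. Here C2 is the ring CH2 next to C3, the ring carbon bearing the (R)-carbinol, and it is carried at the acyl level. The C3–CH(O)Ar bond is then cut as an aldol, and the ArCO–CH2 bond as a Grignard acylation of succinic anhydride.
- Forward order: the chain ArCO–CH2CH2–CO–auxiliary is made and extended by an anti-aldol. The only ring is then closed in one operation at the lactone level. The ketone is reduced to the (S)-carbinol, the lactone C=O to the C2 methylene, and the ethers are removed.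
- Enabling feature: ring carbon C4 bears a benzylic oxygen. At the ketone level its precursor is therefore the single enolisable CH2 of a 4-aryl-4-oxobutanoyl unit, 1,3 to the acyl carbon that becomes C2. The oxygen of added formaldehyde ends five atoms from C2.
- Stereochemistry: C3 and its (R)-carbinol come from the (4R)-benzyloxazolidinone in a MgCl2-catalysed anti-aldol. C4 is set by equilibration to the trans lactone in the key step. The (S)-carbinol comes from Felkin–Anh reduction of the aroyl ketone.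
- Helpers taken out later: the auxiliary (expelled in the key step), the lactone carbonyl (i-Bu2AlH, then Et3SiH/BF3·OEt2), and the silyl and benzyl ethers.

Key step: step 5

Abbreviations: Ar = 4-(benzyloxy)-3-methoxyphenyl; TBS = tert-butyldimethylsilyl.

Assumption: the MgCl2-catalysed anti-aldol of N-acyloxazolidinones is taken to run through the chelated Z-enolate with the aldehyde on the face away from the benzyl group, so the (4R)-auxiliary gives the (2S,3R) adduct; if the sense were opposite, the (4S)-auxiliary would be used instead.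

**Route**

Step 1
Reactants: 1 1-(benzyloxy)-4-bromo-2-methoxybenzene; 2 succinic anhydride
Product: 4 4-Ar-4-oxobutanoic acid, via arylmagnesium bromide 3 (not isolated)
Conditions: Mg, THF, 23 °C to reflux; added to 2 (excess), THF, −78 to 0 °C; aq. HCl
Reagents that add atoms: none
Why: Grignard acylation of a cyclic anhydride, in which the magnesium carboxylate formed beside the new ketone, inverse addition and low temperature should hold back a second addition.

Step 2
Reactants: 4 4-Ar-4-oxobutanoic acid; 5 (4R)-4-benzyl-1,3-oxazolidin-2-one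
Product: 7 (4R)-4-benzyl-3-(4-Ar-4-oxobutanoyl)-1,3-oxazolidin-2-one, via mixed pivalic anhydride 6 (not isolated)
Conditions: t-BuCOCl, Et3N, THF, −20 °C; then LiCl, 5, −20 to 23 °C
Reagents that add atoms: none
Why: N-acylation of the auxiliary through a mixed anhydride (LiCl/Et3N variant), the oxazolidinone attacking the less hindered, non-pivaloyl carbonyl.

Step 3
Reactants: 7 (4R)-4-benzyl-3-(4-Ar-4-oxobutanoyl)-1,3-oxazolidin-2-one; 8 4-(benzyloxy)-3-methoxybenzaldehyde
Product: 10 (4R)-4-benzyl-3-[(2S)-4-Ar-2-{(R)-Ar(hydroxy)methyl}-4-oxobutanoyl]-1,3-oxazolidin-2-one, via trimethylsilyl ether 9 (not isolated)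
Conditions: MgCl2 (10 mol%), Et3N, Me3SiCl, EtOAc, 23 °C; then Bu4NF, AcOH, THF, 0 °C
Reagents that add atoms: none
Why: Magnesium-halide-catalysed direct anti-aldol of an N-acyloxazolidinone, in which soft enolisation of the MgCl2-chelated imide (the unchelated aryl ketone should stay untouched) gives the Z-enolate that adds to the non-enolisable aldehyde through a boat transition state on the face away from the benzyl group, setting the (2S) centre and the anti (R)-carbinol while silylation of the aldolate turns the catalyst over.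

Step 4
Reactants: 10 (4R)-4-benzyl-3-[(2S)-4-Ar-2-{(R)-Ar(hydroxy)methyl}-4-oxobutanoyl]-1,3-oxazolidin-2-one
Product: 11 (4R)-4-benzyl-3-[(2S)-4-Ar-2-{(R)-Ar(TBS-oxy)methyl}-4-oxobutanoyl]-1,3-oxazolidin-2-one
Conditions: t-BuMe2SiOTf, 2,6-lutidine, CH2Cl2, −78 to 0 °C
Reagents that add atoms: tert-butyldimethylsilyl trifluoromethanesulfonate, CC(C)(C)[Si](C)(C)OS(=O)(=O)C(F)(F)F
Why: Silyl ether formation with a silyl triflate and a hindered base, which removes the free carbinol that could otherwise undergo retro-aldol cleavage or hemiketal formation with the γ-ketone in the basic key step.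

Step 5
Reactants: 11 (4R)-4-benzyl-3-[(2S)-4-Ar-2-{(R)-Ar(TBS-oxy)methyl}-4-oxobutanoyl]-1,3-oxazolidin-2-one; 12 formaldehyde (used as paraformaldehyde)
Product: 15 (3S,4R)-4-(Ar-carbonyl)-3-{(R)-Ar(TBS-oxy)methyl}oxolan-2-one (trans), via hydroxymethyl ketone 13 (not isolated), via cis-lactone 14 (not isolated)
Conditions: (CH2O)n, K2CO3 (20 mol%), DMSO, 23 °C; then AcOH
Reagents that add atoms: none
Why: Carbonate reversibly enolises the only CH2 flanking the aryl ketone (the imide α-CH is tertiary and shielded by allylic 1,3-strain), the enolate adds to formaldehyde, and the primary alkoxide so formed, now five atoms from the imide carbonyl, attacks it and expels the oxazolidinone anion, which carries the base into the next cycle. The closest known reaction types are the hydroxymethylation–lactonisation of 3-aroylpropionic acids with formaldehyde to 4-aroylbutyrolactones and the intramolecular alcoholysis of N-acyloxazolidinones. The five-membered ring closes in the 5-exo-trig mode at the acyl carbon, which forms the O1–C2 bond of the later oxolane together with the C4–C5 bond from the aldol. The one new stereocentre, C4, is α to the aryl ketone, so it epimerises under the conditions and settles trans to the bulky C3 substituent (thermodynamic control), while C3 and the silylated carbinol keep the configuration from step 3 because the lactone α-CH is less acidic and more hindered. The step needs monoaddition of formaldehyde and survival of the β-acyloxy ketone; a small excess of formaldehyde, the reversibility of the aldol and a substoichiometric weak base quenched with acetic acid should secure both.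

Step 6
Reactants: 15 (3S,4R)-4-(Ar-carbonyl)-3-{(R)-Ar(TBS-oxy)methyl}oxolan-2-one
Product: 16 (3S,4R)-4-{(S)-Ar(hydroxy)methyl}-3-{(R)-Ar(TBS-oxy)methyl}oxolan-2-one
Conditions: LiBH(s-Bu)3, THF, −78 °C; AcOH, −78 °C
Reagents that add atoms: none
Why: Felkin–Anh-controlled hydride reduction, the bulky borohydride attacking the aryl ketone anti to the C4–C3 ring bond (the larger α-branch) with the ring CH2 inside to give the (S)-carbinol, the ketone reacting much faster than the lactone at −78 °C as in reductions of 7-oxo-dibenzylbutyrolactone lignans, and the cold acidic quench avoiding translactonisation.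

Step 7
Reactants: 16 (3S,4R)-4-{(S)-Ar(hydroxy)methyl}-3-{(R)-Ar(TBS-oxy)methyl}oxolan-2-one
Product: 17 (3S,4R)-4-{(S)-Ar(TBS-oxy)methyl}-3-{(R)-Ar(TBS-oxy)methyl}oxolan-2-one
Conditions: t-BuMe2SiOTf, 2,6-lutidine, CH2Cl2, 0 °C
Reagents that add atoms: tert-butyldimethylsilyl trifluoromethanesulfonate, CC(C)(C)[Si](C)(C)OS(=O)(=O)C(F)(F)F
Why: Silyl ether formation, which keeps the new benzylic hydroxyl from trapping the oxocarbenium ion or ionising in step 9.

Step 8
Reactants: 17 (3S,4R)-4-{(S)-Ar(TBS-oxy)methyl}-3-{(R)-Ar(TBS-oxy)methyl}oxolan-2-one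
Product: 18 (3S,4R)-4-{(S)-Ar(TBS-oxy)methyl}-3-{(R)-Ar(TBS-oxy)methyl}oxolan-2-ol (anomeric mixture)
Conditions: i-Bu2AlH, CH2Cl2, −78 °C; aq. potassium sodium tartrate
Reagents that add atoms: none
Why: Partial reduction of a lactone to the lactol, the tetrahedral aluminium alkoxide persisting at −78 °C until work-up so that the ring C–O bond made in step 5 stays intact.

Step 9
Reactants: 18 (3S,4R)-4-{(S)-Ar(TBS-oxy)methyl}-3-{(R)-Ar(TBS-oxy)methyl}oxolan-2-ol
Product: 20 (3R,4R)-3-{(R)-Ar(TBS-oxy)methyl}-4-{(S)-Ar(TBS-oxy)methyl}oxolane, via oxocarbenium ion 19 (not isolated)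
Conditions: Et3SiH, BF3·OEt2, CH2Cl2, −78 °C
Reagents that add atoms: none
Why: Ionic hydrogenation (reductive deoxygenation) of a lactol, BF3 ionising the anomeric C–OH to the cyclic oxocarbenium ion that Et3SiH reduces to the C2 methylene, with the benzylic silyl ethers expected to survive at −78 °C as p-methoxybenzyl ethers do.

Step 10
Reactants: 20 (3R,4R)-3-{(R)-Ar(TBS-oxy)methyl}-4-{(S)-Ar(TBS-oxy)methyl}oxolane
Product: 21 (S)-Ar{(3R,4R)-4-[(R)-Ar(hydroxy)methyl]oxolan-3-yl}methanol
Conditions: Bu4NF, AcOH, THF, 23 °C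
Reagents that add atoms: none
Why: Fluoride-mediated desilylation, buffered with acetic acid so that neither strong base nor acid acts on the electron-rich benzylic alcohols.

Step 11
Reactants: 21 (S)-Ar{(3R,4R)-4-[(R)-Ar(hydroxy)methyl]oxolan-3-yl}methanol
Product: 22 (S)-(4-hydroxy-3-methoxyphenyl){(3R,4R)-4-[(R)-hydroxy(4-hydroxy-3-methoxyphenyl)methyl]oxolan-3-yl}methanol (target)
Conditions: H2 (1 atm), Pd/C, EtOAc–EtOH, 23 °C
Reagents that add atoms: none
Why: Hydrogenolysis of aryl benzyl ethers over palladium on carbon under neutral conditions, which should be faster than C–O hydrogenolysis of the secondary benzylic alcohols, as in the debenzylation of lignin model compounds.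

**Compound list**

1 | 1-(benzyloxy)-4-bromo-2-methoxybenzene | COc1cc(Br)ccc1OCc1ccccc1 | starting material
2 | succinic anhydride | O=C1CCC(=O)O1 | starting material
3 | [4-(benzyloxy)-3-methoxyphenyl]magnesium bromide | COc1cc([Mg]Br)ccc1OCc1ccccc1 | intermediate
4 | 4-[4-(benzyloxy)-3-methoxyphenyl]-4-oxobutanoic acid | COc1cc(C(=O)CCC(=O)O)ccc1OCc1ccccc1 | intermediate
5 | (4R)-4-benzyl-1,3-oxazolidin-2-one | O=C1N[C@H](Cc2ccccc2)CO1 | starting material
6 | 4-Ar-4-oxobutanoic pivalic anhydride | COc1cc(C(=O)CCC(=O)OC(=O)C(C)(C)C)ccc1OCc1ccccc1 | intermediate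
7 | (4R)-4-benzyl-3-(4-Ar-4-oxobutanoyl)-1,3-oxazolidin-2-one | COc1cc(C(=O)CCC(=O)N2[C@H](Cc3ccccc3)COC2=O)ccc1OCc1ccccc1 | intermediate
8 | 4-(benzyloxy)-3-methoxybenzaldehyde | COc1cc(C=O)ccc1OCc1ccccc1 | starting material
9 | (4R)-4-benzyl-3-[(2S)-4-Ar-2-{(R)-Ar(trimethylsilyloxy)methyl}-4-oxobutanoyl]-1,3-oxazolidin-2-one | O=C(N1[C@H](Cc2ccccc2)COC1=O)[C@@H](CC(=O)c1ccc(OCc2ccccc2)c(OC)c1)[C@@H](O[Si](C)(C)C)c1ccc(OCc2ccccc2)c(OC)c1 | intermediate
10 | (4R)-4-benzyl-3-[(2S)-4-Ar-2-{(R)-Ar(hydroxy)methyl}-4-oxobutanoyl]-1,3-oxazolidin-2-one | O=C(N1[C@H](Cc2ccccc2)COC1=O)[C@@H](CC(=O)c1ccc(OCc2ccccc2)c(OC)c1)[C@@H](O)c1ccc(OCc2ccccc2)c(OC)c1 | intermediate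
11 | (4R)-4-benzyl-3-[(2S)-4-Ar-2-{(R)-Ar(TBS-oxy)methyl}-4-oxobutanoyl]-1,3-oxazolidin-2-one | O=C(N1[C@H](Cc2ccccc2)COC1=O)[C@@H](CC(=O)c1ccc(OCc2ccccc2)c(OC)c1)[C@@H](O[Si](C)(C)C(C)(C)C)c1ccc(OCc2ccccc2)c(OC)c1 | intermediate
12 | formaldehyde (as paraformaldehyde) | C=O | starting material
13 | (4R)-4-benzyl-3-[(2S)-4-Ar-2-{(R)-Ar(TBS-oxy)methyl}-3-(hydroxymethyl)-4-oxobutanoyl]-1,3-oxazolidin-2-one, both C3 epimers | O=C(N1[C@H](Cc2ccccc2)COC1=O)[C@@H](C(CO)C(=O)c1ccc(OCc2ccccc2)c(OC)c1)[C@@H](O[Si](C)(C)C(C)(C)C)c1ccc(OCc2ccccc2)c(OC)c1 | intermediate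
14 | (3S,4S)-4-(Ar-carbonyl)-3-{(R)-Ar(TBS-oxy)methyl}oxolan-2-one (cis) | COc1cc(C(=O)[C@@H]2COC(=O)[C@@H]2[C@@H](O[Si](C)(C)C(C)(C)C)c2ccc(OCc3ccccc3)c(OC)c2)ccc1OCc1ccccc1 | intermediate
15 | (3S,4R)-4-(Ar-carbonyl)-3-{(R)-Ar(TBS-oxy)methyl}oxolan-2-one (trans) | COc1cc(C(=O)[C@H]2COC(=O)[C@@H]2[C@@H](O[Si](C)(C)C(C)(C)C)c2ccc(OCc3ccccc3)c(OC)c2)ccc1OCc1ccccc1 | intermediate
16 | (3S,4R)-4-{(S)-Ar(hydroxy)methyl}-3-{(R)-Ar(TBS-oxy)methyl}oxolan-2-one | COc1cc([C@@H](O)[C@H]2COC(=O)[C@@H]2[C@@H](O[Si](C)(C)C(C)(C)C)c2ccc(OCc3ccccc3)c(OC)c2)ccc1OCc1ccccc1 | intermediate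
17 | (3S,4R)-4-{(S)-Ar(TBS-oxy)methyl}-3-{(R)-Ar(TBS-oxy)methyl}oxolan-2-one | COc1cc([C@@H](O[Si](C)(C)C(C)(C)C)[C@H]2COC(=O)[C@@H]2[C@@H](O[Si](C)(C)C(C)(C)C)c2ccc(OCc3ccccc3)c(OC)c2)ccc1OCc1ccccc1 | intermediate
18 | (3S,4R)-4-{(S)-Ar(TBS-oxy)methyl}-3-{(R)-Ar(TBS-oxy)methyl}oxolan-2-ol, anomeric mixture | COc1cc([C@@H](O[Si](C)(C)C(C)(C)C)[C@H]2COC(O)[C@@H]2[C@@H](O[Si](C)(C)C(C)(C)C)c2ccc(OCc3ccccc3)c(OC)c2)ccc1OCc1ccccc1 | intermediate
19 | cyclic oxocarbenium ion from 18 (O1=C2 cation, same substituents) | COc1cc([C@@H](O[Si](C)(C)C(C)(C)C)[C@H]2C[O+]=C[C@@H]2[C@@H](O[Si](C)(C)C(C)(C)C)c2ccc(OCc3ccccc3)c(OC)c2)ccc1OCc1ccccc1 | intermediate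
20 | (3R,4R)-3-{(R)-Ar(TBS-oxy)methyl}-4-{(S)-Ar(TBS-oxy)methyl}oxolane | COc1cc([C@@H](O[Si](C)(C)C(C)(C)C)[C@H]2COC[C@@H]2[C@@H](O[Si](C)(C)C(C)(C)C)c2ccc(OCc3ccccc3)c(OC)c2)ccc1OCc1ccccc1 | intermediate
21 | (S)-Ar{(3R,4R)-4-[(R)-Ar(hydroxy)methyl]oxolan-3-yl}methanol | COc1cc([C@@H](O)[C@H]2COC[C@@H]2[C@@H](O)c2ccc(OCc3ccccc3)c(OC)c2)ccc1OCc1ccccc1 | intermediate
22 | (S)-(4-hydroxy-3-methoxyphenyl){(3R,4R)-4-[(R)-hydroxy(4-hydroxy-3-methoxyphenyl)methyl]oxolan-3-yl}methanol | COc1cc([C@@H](O)[C@H]2COC[C@@H]2[C@@H](O)c2ccc(O)c(OC)c2)ccc1O | target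

Total step count: 11. Longest linear sequence: 11 steps (1 to 22).

**Steps most likely to fail**

Step 5. Base-induced β-elimination of the lactone carboxylate from the product (retro-oxa-Michael opening), a second hydroxymethylation at C4, or attack of the ketone enolate on the carbamate carbonyl may compete with the cascade. The fallback separates enolisation, C–C bond formation and ring closure. It sets out from 11: kinetic deprotonation with LiN(SiMe3)2 and trapping with Me3SiCl at −78 °C should give the silyl enol ether F1. A Mukaiyama hydroxymethylation with aqueous formaldehyde and catalytic Sc(OTf)3 should give the hydroxymethyl ketone 13, this time isolated. Lactonisation with catalytic 4-(dimethylamino)pyridine in toluene, which also equilibrates C4, should return to the route at 15.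

Step 9. Lewis-acid ionisation of the electron-rich benzylic silyl ethers (loss of a protecting group followed by reduction or participation) may compete with ionisation of the lactol. The fallback avoids Lewis acid altogether and sets out from 17: LiAlH4 in THF should give the 1,4-diol F2, and a Mitsunobu cyclodehydration (PPh3, diisopropyl azodicarboxylate, THF) should close the oxolane and return to the route at 20.

Step 6. Facial selectivity of the substrate-controlled hydride addition may be insufficient, or the basic hydride may enolise the β-acyloxy ketone. The fallback moves the control from the substrate to a catalyst and sets out from 15: Corey–Bakshi–Shibata reduction with 2-methyl-CBS-oxazaborolidine (enantiomer chosen for the drawn configuration) and BH3·SMe2, in which the aryl group acts as the large substituent, should give the (S)-carbinol and return to the route at 16 without a new intermediate.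

Further compounds
F1 | step 5 | (4R)-4-benzyl-3-[(2S,3Z)-4-Ar-2-{(R)-Ar(TBS-oxy)methyl}-4-(trimethylsilyloxy)but-3-enoyl]-1,3-oxazolidin-2-one | O=C(N1[C@H](Cc2ccccc2)COC1=O)[C@@H](/C=C(\O[Si](C)(C)C)c1ccc(OCc2ccccc2)c(OC)c1)[C@@H](O[Si](C)(C)C(C)(C)C)c1ccc(OCc2ccccc2)c(OC)c1
F2 | step 9 | (2R,3R)-2-{(S)-Ar(TBS-oxy)methyl}-3-{(R)-Ar(TBS-oxy)methyl}butane-1,4-diol | COc1cc([C@@H](O[Si](C)(C)C(C)(C)C)[C@H]([C@H](CO)[C@@H](O[Si](C)(C)C(C)(C)C)c2ccc(OCc3ccccc3)c(OC)c2)CO)ccc1OCc1ccccc1
F0 | step 6 | none | none
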